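**Strategy.** The methylcyclohexene (C1 bears the flavone, C2=C3 is the alkene, C5 bears the 2,4-dihydroxyphenyl ring D, C6 bears the aroyl group) is closed late at the C5–C6 bond, not by a Diels–Alder reaction. The step exploits that C5 is benzylic to an ortho/para-dioxygenated ring, hence a latent quinone-methide-type cation, while C6 is the α-carbon of an aryl ketone. The precursor is an acyclic (3R,4Z)-7-hydroxyhept-4-en-1-one carrying the flavone at C3. One-pot enol silane formation and ionisation should close the ring and set two stereocentres under control of C3. C3 comes from a rhodium-catalysed asymmetric conjugate addition of a cyclic Z-alkenylboronic acid to an 8-flavonyl enone.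

Key step: step 17

**Remarks.**
- Abbreviations: TBS = tert-butyldimethylsilyl; TMS = trimethylsilyl; prenyl = 3-methylbut-2-en-1-yl; Fl = 4-oxo-3-prenyl-2-[4-(prenyloxy)-2-(TBS-oxy)phenyl]-5,7-bis(TBS-oxy)-4H-chromen-8-yl; ring E = the aroyl ring.
- The carbinol carbon of 20–23 is racemic and that of 24 and 25 is a pair of epimers. It is written without configuration because it becomes planar in step 17.
- (S)-BINAP in step 16 is assigned by analogy with the empirical facial model for E-configured acyclic enones. If the sense were the opposite, (R)-BINAP would be used.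

**Step 1**
Reactants: 1 2,4,6-trihydroxyacetophenone
Product: 2 1-[2-hydroxy-4,6-bis(TBS-oxy)phenyl]ethan-1-one
Conditions: TBSCl (2.1 equiv), imidazole, DMF, 0 °C to rt
Reagents that add atoms: tert-butyldimethylsilyl chloride CC(C)(C)[Si](C)(C)Cl
Why: Silyl ether formation stops at the bis-ether because the remaining ortho hydroxyl is hydrogen-bonded to the acetyl group.

**Step 2**
Reactants: 2 1-[2-hydroxy-4,6-bis(TBS-oxy)phenyl]ethan-1-one
Product: 3 1-[2-hydroxy-3-iodo-4,6-bis(TBS-oxy)phenyl]ethan-1-one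
Conditions: N-iodosuccinimide, MeCN, 0 °C, dark
Reagents that add atoms: N-iodosuccinimide O=C1CCC(=O)N1I
Why: Electrophilic aromatic iodination should occur ortho to the free phenol at C3, since C5 is flanked by two bulky silyloxy groups.

**Step 3**
Reactants: 3 1-[2-hydroxy-3-iodo-4,6-bis(TBS-oxy)phenyl]ethan-1-one
Product: 4 1-[2-hydroxy-3-iodo-4,6-bis(TBS-oxy)phenyl]-5-methylhex-4-en-1-one
Conditions: LiN(iPr)2 (2.2 equiv), THF, −78 °C; prenyl bromide, −78 to −20 °C; aq NH4Cl
Reagents that add atoms: prenyl bromide CC(C)=CCBr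
Why: Alkylation of the phenoxide–enolate dianion takes place at the more nucleophilic enolate carbon and installs the carbon chain that becomes C3 of the flavone and its prenyl group.

**Step 4**
Reactants: 5 methyl 2,4-dihydroxybenzoate
Product: 6 methyl 2-hydroxy-4-(prenyloxy)benzoate
Conditions: prenyl bromide, K2CO3, acetone, reflux
Reagents that add atoms: prenyl bromide CC(C)=CCBr
Why: Williamson etherification is selective for the 4-hydroxyl because the 2-hydroxyl is hydrogen-bonded to the ester.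

**Step 5**
Reactants: 6 methyl 2-hydroxy-4-(prenyloxy)benzoate
Product: 7 2-hydroxy-4-(prenyloxy)benzoic acid
Conditions: LiOH, THF/MeOH/H2O, 50 °C; then 1 M HCl to pH 3, 0 °C
Reagents that add atoms: lithium hydroxide [Li+].[OH-]
Why: Saponification of the salicylate ester leaves the base-stable aryl prenyl ether untouched.

**Step 6**
Reactants: 7 2-hydroxy-4-(prenyloxy)benzoic acid
Product: 8 TBS 2-(TBS-oxy)-4-(prenyloxy)benzoate
Conditions: TBSCl (2.3 equiv), imidazole, DMF, rt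
Reagents that add atoms: tert-butyldimethylsilyl chloride CC(C)(C)[Si](C)(C)Cl
Why: Silylation of both the phenol and the acid gives a silyl ester that can be turned into the acid chloride without free HCl.

**Step 7**
Reactants: 8 TBS 2-(TBS-oxy)-4-(prenyloxy)benzoate; 4 1-[2-hydroxy-3-iodo-4,6-bis(TBS-oxy)phenyl]-5-methylhex-4-en-1-one
Product: 10 1-[2-hydroxy-3-iodo-4,6-bis(TBS-oxy)phenyl]-2-prenyl-3-[4-(prenyloxy)-2-(TBS-oxy)phenyl]propane-1,3-dione, via acid chloride 9 (not isolated)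
Conditions: 8, (COCl)2, DMF (cat.), CH2Cl2, 0 °C, then evaporation; 4, LiN(SiMe3)2 (3.1 equiv), THF, −78 °C, then 9, −78 °C to rt; AcOH
Reagents that add atoms: oxalyl chloride ClC(=O)C(Cl)=O (chlorine of intermediate 9)
Why: The silyl ester is converted into the acid chloride under neutral conditions and the lithium dianion of 4 is C-acylated (Claisen-type acylation), any O-acylated ester converging on the same diketone by Baker–Venkataraman acyl transfer under the excess base.

**Step 8**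
Reactants: 10 1-[2-hydroxy-3-iodo-4,6-bis(TBS-oxy)phenyl]-2-prenyl-3-[4-(prenyloxy)-2-(TBS-oxy)phenyl]propane-1,3-dione
Product: 11 8-iodo-3-prenyl-2-[4-(prenyloxy)-2-(TBS-oxy)phenyl]-5,7-bis(TBS-oxy)-4H-chromen-4-one
Conditions: AcOH, NaOAc, 80 °C
Reagents that add atoms: none
Why: Cyclodehydration of the 2-hydroxyaryl 1,3-diketone through the only free phenol, which is ortho to iodine, gives the chromone and fixes the iodine at C8, while the buffered weak acid spares the prenyl ether.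

**Step 9**
Reactants: 12 2,4-dihydroxyacetophenone
Product: 13 1-(2,4-dihydroxy-3-prenylphenyl)ethan-1-one
Conditions: prenyl bromide, aq KOH (10%), 0 °C to rt
Reagents that add atoms: prenyl bromide CC(C)=CCBr
Why: C-alkylation of the resorcinol phenolate in water occurs at the carbon between the two oxygens, and the O-alkylated and 5-alkylated isomers are removed by chromatography.

**Step 10**
Reactants: 13 1-(2,4-dihydroxy-3-prenylphenyl)ethan-1-one
Product: 14 1-[3-prenyl-2,4-bis(TBS-oxy)phenyl]ethan-1-one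
Conditions: TBSOTf (2.5 equiv), 2,6-lutidine, CH2Cl2, 0 °C to rt
Reagents that add atoms: tert-butyldimethylsilyl triflate CC(C)(C)[Si](C)(C)OS(=O)(=O)C(F)(F)F
Why: The silyl triflate is reactive enough to silylate the hindered, chelated 2-hydroxyl as well, which must be blocked so that the later vinyl ketone cannot close to a chromanone.

**Step 11**
Reactants: 14 1-[3-prenyl-2,4-bis(TBS-oxy)phenyl]ethan-1-one
Product: 16 1-[3-prenyl-2,4-bis(TBS-oxy)phenyl]prop-2-en-1-one, via Mannich base 15 (not isolated)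
Conditions: paraformaldehyde, iPr2NH2+ CF3CO2− (1 equiv), CF3CO2H (cat.), THF, reflux; used at once
Reagents that add atoms: formaldehyde (as paraformaldehyde) C=O; diisopropylammonium trifluoroacetate CC(C)[NH2+]C(C)C.[O-]C(=O)C(F)(F)F (nitrogen of intermediate 15)
Why: Mannich condensation at the methyl group followed by elimination of the amine (α-methylenation) gives the aryl vinyl ketone.

**Step 12**
Reactants: 11 8-iodo-3-prenyl-2-[4-(prenyloxy)-2-(TBS-oxy)phenyl]-5,7-bis(TBS-oxy)-4H-chromen-4-one; 16 1-[3-prenyl-2,4-bis(TBS-oxy)phenyl]prop-2-en-1-one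
Product: 17 (E)-3-Fl-1-[3-prenyl-2,4-bis(TBS-oxy)phenyl]prop-2-en-1-one
Conditions: Pd2(dba)3 (5 mol %), P(t-Bu)3·HBF4 (12 mol %), Cy2NMe, 1,4-dioxane, 70 °C
Reagents that add atoms: none
Why: Mizoroki–Heck reaction with syn insertion at the terminal carbon and syn β-hydride elimination gives the E-enone, and the trisubstituted prenyl alkenes do not insert.

**Step 13**
Reactants: 18 2,4-dihydroxybenzaldehyde
Product: 19 2,4-bis(TBS-oxy)benzaldehyde
Conditions: TBSCl (2.3 equiv), imidazole, DMF, rt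
Reagents that add atoms: tert-butyldimethylsilyl chloride CC(C)(C)[Si](C)(C)Cl
Why: Exhaustive silyl ether formation protects both phenols of ring D, which later stabilise the benzylic cation as silyloxy donors.

**Step 14**
Reactants: 19 2,4-bis(TBS-oxy)benzaldehyde
Product: 20 rac-1-[2,4-bis(TBS-oxy)phenyl]-3-methylbut-3-en-1-ol
Conditions: Zn dust, 3-bromo-2-methylpropene, THF/sat. aq NH4Cl, 0 °C to rt
Reagents that add atoms: 3-bromo-2-methylpropene CC(=C)CBr
Why: Barbier allylation in the presence of aqueous NH4Cl protonates the alkoxide at once, so that no aryl-to-alkyl silyl migration can follow.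

**Step 15**
Reactants: 20 rac-1-[2,4-bis(TBS-oxy)phenyl]-3-methylbut-3-en-1-ol
Product: 23 rac-6-[2,4-bis(TBS-oxy)phenyl]-4-methyl-5,6-dihydro-2H-1,2-oxaborinin-2-ol, via mixed butyl vinylboronate 21 (not isolated), via cyclic butyl boronate 22 (not isolated)
Conditions: vinylboronic acid dibutyl ester, CH2Cl2, rt, then vacuum; second-generation Grubbs catalyst RuCl2(=CHPh)(PCy3)(H2IMes) (5 mol %), CH2Cl2, 40 °C; H2O work-up
Reagents that add atoms: vinylboronic acid dibutyl ester C=CB(OCCCC)OCCCC; water O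
Why: Transesterification tethers the vinylboron unit to the carbinol oxygen and ring-closing metathesis with the 1,1-disubstituted alkene closes a six-membered ring, so the trisubstituted alkenylboron is necessarily Z.

**Step 16**
Reactants: 17 (E)-3-Fl-1-[3-prenyl-2,4-bis(TBS-oxy)phenyl]prop-2-en-1-one; 23 rac-6-[2,4-bis(TBS-oxy)phenyl]-4-methyl-5,6-dihydro-2H-1,2-oxaborinin-2-ol
Product: 24 (3R,4Z)-7-[2,4-bis(TBS-oxy)phenyl]-3-Fl-7-hydroxy-5-methyl-1-[3-prenyl-2,4-bis(TBS-oxy)phenyl]hept-4-en-1-one (both C7 epimers)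
Conditions: [Rh(OH)(cod)]2 (3 mol %), (S)-BINAP (7 mol %), 23 (2.5 equiv), 1,4-dioxane/H2O 10:1, 50 °C
Reagents that add atoms: none
Why: In this Hayashi–Miyaura conjugate addition the alkenyl group passes from boron to rhodium with retention of the Z geometry, the ligand-controlled enantioface-selective insertion of the E-enone sets the (3R) centre, and water protonates the rhodium enolate under base-free conditions that spare the aryl silyl ethers.

**Step 17**
Reactants: 24 (3R,4Z)-7-[2,4-bis(TBS-oxy)phenyl]-3-Fl-7-hydroxy-5-methyl-1-[3-prenyl-2,4-bis(TBS-oxy)phenyl]hept-4-en-1-one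
Product: 27 hepta-TBS ether of target 28 in the (1S,5R,6S) configuration, via bis-TMS enol ether 25 (not isolated), via benzylic cation 26 (not isolated)
Conditions: iPr2NEt (2.5 equiv), TMSOTf (2.3 equiv), CH2Cl2, −78 to 0 °C; then TMSOTf (0.5 equiv), −78 to −40 °C; aq NaHCO3
Reagents that add atoms: trimethylsilyl triflate C[Si](C)(C)OS(=O)(=O)C(F)(F)F (trimethylsilyl groups of intermediate 25; trimethylsilyl group plus triflate counter-ion of intermediate 26)
Why: The silyl triflate and the amine first convert the aryl ketone into its (Z)-trimethylsilyl enol ether and the carbinol into its silyl ether (25); the small excess of silyl triflate then ionises the benzylic C–O bond, which is feasible at low temperature because this carbon carries the 2,4-dioxygenated ring D, and the enol silane carbon attacks cation 26 to form the C6–C5 bond with return of the silyl triflate. The closest known reaction type is the Mukaiyama-type SN1 alkylation of a silyl enol ether by a stabilised benzylic cation, run here intramolecularly as a one-pot enol silane formation and alkylation. The cyclohexene is closed in the 6-(enolexo)-exo-trig mode, the preformed Z-trisubstituted alkene holding the two termini cis. The existing centre C1 should control both new centres: allylic 1,3-strain places its hydrogen in the enol plane so that the cation approaches anti to the flavonyl group, and in the chair-like transition state the aryl group of the planar cation sits equatorial, which leads to the all-trans (1S,5R,6S) isomer, while the carbinol configuration of 24 is erased on ionisation and C6 stays epimerisable towards the same all-equatorial isomer. The step needs ionisation at the benzylic position only, in the presence of three prenyl groups and an aryl prenyl ether, and ring closure faster than proton loss to the conjugated diene; the strong cation stabilisation by ring D, the buffered substoichiometric Lewis acid at low temperature and the six-membered intramolecular closure should secure this.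

**Step 18**
Reactants: 27 hepta-TBS ether of target 28 in the (1S,5R,6S) configuration
Product: 28 8-[(1S,5R,6S)-6-[2,4-dihydroxy-3-prenylbenzoyl]-5-(2,4-dihydroxyphenyl)-3-methylcyclohex-2-en-1-yl]-5,7-dihydroxy-2-[2-hydroxy-4-(prenyloxy)phenyl]-3-prenyl-4H-chromen-4-one (CNP0082413.1)
Conditions: Bu4NF (8 equiv), AcOH (8 equiv), THF, 0 °C to rt
Reagents that add atoms: none
Why: Buffered fluoride cleaves all seven aryl silyl ethers without touching the prenyl groups or the aryl prenyl ether, and any epimerisation at C6 can only lead to the all-equatorial target.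

**Compound list**

1 | 2,4,6-trihydroxyacetophenone | CC(=O)c1c(O)cc(O)cc1O | starting material
2 | 1-[2-hydroxy-4,6-bis(TBS-oxy)phenyl]ethan-1-one | CC(=O)c1c(O)cc(O[Si](C)(C)C(C)(C)C)cc1O[Si](C)(C)C(C)(C)C | intermediate
3 | 1-[2-hydroxy-3-iodo-4,6-bis(TBS-oxy)phenyl]ethan-1-one | CC(=O)c1c(O)c(I)c(O[Si](C)(C)C(C)(C)C)cc1O[Si](C)(C)C(C)(C)C | intermediate
4 | 1-[2-hydroxy-3-iodo-4,6-bis(TBS-oxy)phenyl]-5-methylhex-4-en-1-one | CC(C)=CCCC(=O)c1c(O)c(I)c(O[Si](C)(C)C(C)(C)C)cc1O[Si](C)(C)C(C)(C)C | intermediate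
5 | methyl 2,4-dihydroxybenzoate | COC(=O)c1ccc(O)cc1O | starting material
6 | methyl 2-hydroxy-4-(prenyloxy)benzoate | COC(=O)c1ccc(OCC=C(C)C)cc1O | intermediate
7 | 2-hydroxy-4-(prenyloxy)benzoic acid | OC(=O)c1ccc(OCC=C(C)C)cc1O | intermediate
8 | TBS 2-(TBS-oxy)-4-(prenyloxy)benzoate | CC(C)=CCOc1ccc(C(=O)O[Si](C)(C)C(C)(C)C)c(O[Si](C)(C)C(C)(C)C)c1 | intermediate
9 | 2-(TBS-oxy)-4-(prenyloxy)benzoyl chloride (not isolated) | CC(C)=CCOc1ccc(C(Cl)=O)c(O[Si](C)(C)C(C)(C)C)c1 | intermediate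
10 | 1-[2-hydroxy-3-iodo-4,6-bis(TBS-oxy)phenyl]-2-prenyl-3-[4-(prenyloxy)-2-(TBS-oxy)phenyl]propane-1,3-dione | CC(C)=CCC(C(=O)c1c(O)c(I)c(O[Si](C)(C)C(C)(C)C)cc1O[Si](C)(C)C(C)(C)C)C(=O)c1ccc(OCC=C(C)C)cc1O[Si](C)(C)C(C)(C)C | intermediate
11 | 8-iodo-3-prenyl-2-[4-(prenyloxy)-2-(TBS-oxy)phenyl]-5,7-bis(TBS-oxy)-4H-chromen-4-one | CC(C)=CCOc1ccc(-c2oc3c(I)c(O[Si](C)(C)C(C)(C)C)cc(O[Si](C)(C)C(C)(C)C)c3c(=O)c2CC=C(C)C)c(O[Si](C)(C)C(C)(C)C)c1 | intermediate
12 | 2,4-dihydroxyacetophenone | CC(=O)c1ccc(O)cc1O | starting material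
13 | 1-(2,4-dihydroxy-3-prenylphenyl)ethan-1-one | CC(=O)c1ccc(O)c(CC=C(C)C)c1O | intermediate
14 | 1-[3-prenyl-2,4-bis(TBS-oxy)phenyl]ethan-1-one | CC(=O)c1ccc(O[Si](C)(C)C(C)(C)C)c(CC=C(C)C)c1O[Si](C)(C)C(C)(C)C | intermediate
15 | 3-(diisopropylamino)-1-[3-prenyl-2,4-bis(TBS-oxy)phenyl]propan-1-one, Mannich base (not isolated) | CC(C)N(CCC(=O)c1ccc(O[Si](C)(C)C(C)(C)C)c(CC=C(C)C)c1O[Si](C)(C)C(C)(C)C)C(C)C | intermediate
16 | 1-[3-prenyl-2,4-bis(TBS-oxy)phenyl]prop-2-en-1-one | C=CC(=O)c1ccc(O[Si](C)(C)C(C)(C)C)c(CC=C(C)C)c1O[Si](C)(C)C(C)(C)C | intermediate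
17 | (E)-3-Fl-1-[3-prenyl-2,4-bis(TBS-oxy)phenyl]prop-2-en-1-one | CC(C)=CCOc1ccc(-c2oc3c(/C=C/C(=O)c4ccc(O[Si](C)(C)C(C)(C)C)c(CC=C(C)C)c4O[Si](C)(C)C(C)(C)C)c(O[Si](C)(C)C(C)(C)C)cc(O[Si](C)(C)C(C)(C)C)c3c(=O)c2CC=C(C)C)c(O[Si](C)(C)C(C)(C)C)c1 | intermediate
18 | 2,4-dihydroxybenzaldehyde | O=Cc1ccc(O)cc1O | starting material
19 | 2,4-bis(TBS-oxy)benzaldehyde | O=Cc1ccc(O[Si](C)(C)C(C)(C)C)cc1O[Si](C)(C)C(C)(C)C | intermediate
20 | rac-1-[2,4-bis(TBS-oxy)phenyl]-3-methylbut-3-en-1-ol | CC(=C)CC(O)c1ccc(O[Si](C)(C)C(C)(C)C)cc1O[Si](C)(C)C(C)(C)C | intermediate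
21 | butyl 1-[2,4-bis(TBS-oxy)phenyl]-3-methylbut-3-en-1-yl vinylboronate (not isolated) | C=CB(OCCCC)OC(CC(C)=C)c1ccc(O[Si](C)(C)C(C)(C)C)cc1O[Si](C)(C)C(C)(C)C | intermediate
22 | 2-butoxy-6-[2,4-bis(TBS-oxy)phenyl]-4-methyl-5,6-dihydro-2H-1,2-oxaborinine (not isolated) | CCCCOB1C=C(C)CC(c2ccc(O[Si](C)(C)C(C)(C)C)cc2O[Si](C)(C)C(C)(C)C)O1 | intermediate
23 | rac-6-[2,4-bis(TBS-oxy)phenyl]-4-methyl-5,6-dihydro-2H-1,2-oxaborinin-2-ol | OB1C=C(C)CC(c2ccc(O[Si](C)(C)C(C)(C)C)cc2O[Si](C)(C)C(C)(C)C)O1 | intermediate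
24 | (3R,4Z)-7-[2,4-bis(TBS-oxy)phenyl]-3-Fl-7-hydroxy-5-methyl-1-[3-prenyl-2,4-bis(TBS-oxy)phenyl]hept-4-en-1-one, C7 epimers | CC(C)=CCOc1ccc(-c2oc3c([C@H](CC(=O)c4ccc(O[Si](C)(C)C(C)(C)C)c(CC=C(C)C)c4O[Si](C)(C)C(C)(C)C)/C=C(C)\CC(O)c4ccc(O[Si](C)(C)C(C)(C)C)cc4O[Si](C)(C)C(C)(C)C)c(O[Si](C)(C)C(C)(C)C)cc(O[Si](C)(C)C(C)(C)C)c3c(=O)c2CC=C(C)C)c(O[Si](C)(C)C(C)(C)C)c1 | intermediate
25 | bis-TMS enol ether from 24: (1Z,4Z)-1,7-bis(TMS-oxy)hepta-1,4-diene, C3 arranged as in 24 (descriptor 3S by priority change), C7 epimers (not isolated) | CC(C)=CCOc1ccc(-c2oc3c([C@H](/C=C(\O[Si](C)(C)C)c4ccc(O[Si](C)(C)C(C)(C)C)c(CC=C(C)C)c4O[Si](C)(C)C(C)(C)C)/C=C(C)\CC(O[Si](C)(C)C)c4ccc(O[Si](C)(C)C(C)(C)C)cc4O[Si](C)(C)C(C)(C)C)c(O[Si](C)(C)C(C)(C)C)cc(O[Si](C)(C)C(C)(C)C)c3c(=O)c2CC=C(C)C)c(O[Si](C)(C)C(C)(C)C)c1 | intermediate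
26 | benzylic cation from 25 (C7 cationic, stabilised by ring D), as its triflate (not isolated) | CC(C)=CCOc1ccc(-c2oc3c([C@H](/C=C(\O[Si](C)(C)C)c4ccc(O[Si](C)(C)C(C)(C)C)c(CC=C(C)C)c4O[Si](C)(C)C(C)(C)C)/C=C(C)\C[CH+]c4ccc(O[Si](C)(C)C(C)(C)C)cc4O[Si](C)(C)C(C)(C)C)c(O[Si](C)(C)C(C)(C)C)cc(O[Si](C)(C)C(C)(C)C)c3c(=O)c2CC=C(C)C)c(O[Si](C)(C)C(C)(C)C)c1.[O-]S(=O)(=O)C(F)(F)F | intermediate
27 | hepta-TBS ether of the target, (1S,5R,6S) | CC(C)=CCOc1ccc(-c2oc3c([C@H]4C=C(C)C[C@@H](c5ccc(O[Si](C)(C)C(C)(C)C)cc5O[Si](C)(C)C(C)(C)C)[C@@H]4C(=O)c4ccc(O[Si](C)(C)C(C)(C)C)c(CC=C(C)C)c4O[Si](C)(C)C(C)(C)C)c(O[Si](C)(C)C(C)(C)C)cc(O[Si](C)(C)C(C)(C)C)c3c(=O)c2CC=C(C)C)c(O[Si](C)(C)C(C)(C)C)c1 | intermediate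
28 | 8-[(1S,5R,6S)-6-[2,4-dihydroxy-3-prenylbenzoyl]-5-(2,4-dihydroxyphenyl)-3-methylcyclohex-2-en-1-yl]-5,7-dihydroxy-2-[2-hydroxy-4-(prenyloxy)phenyl]-3-prenyl-4H-chromen-4-one | CC(C)=CCOc1ccc(-c2oc3c([C@H]4C=C(C)C[C@@H](c5ccc(O)cc5O)[C@@H]4C(=O)c4ccc(O)c(CC=C(C)C)c4O)c(O)cc(O)c3c(=O)c2CC=C(C)C)c(O)c1 | target

**Totals.** 18 steps in all; longest linear sequence 9 steps (1 → 2 → 3 → 4 → 10 → 11 → 17 → 24 → 27 → 28; the sequence from 5 is equally long).

**Steps most likely to fail**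

1. Step 16. Insertion at the β-carbon may be slow because the flavonyl group carries two ortho substituents, so that protodeboronation of the alkenylboron reagent outruns addition and facial selectivity erodes. The fallback sets out from 17 and comes back at 24. Brief methanolysis (K2CO3, MeOH/THF, −20 °C) should cleave first the silyl ether of the most acidic phenol, the 7-hydroxyl that is vinylogous to both the chromone carbonyl and the enone, to give the 7-hydroxy enone F1. The free ortho hydroxyl then binds boronic acid 23 as a boronate and delivers the alkenyl group to the β-carbon from within the complex, without a metal, under chiral diol catalysis (3,3′-dibromo-BINOL in the enantiomer that leads to the 3R product, molecular sieves, toluene, 40 °C) to give the 7-hydroxy keto alcohol F2. Silylation of the phenol (TBSCl, imidazole, DMF, 0 °C) returns to 24.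

2. Step 17. The cation may lose a proton to the conjugated diene, the ring may close through the transition state with an axial aryl group to give the C5 epimer, or the silyl triflate may cleave the aryl prenyl ether. The fallback forms the same bond by an anionic ortho-quinone methide Michael addition; it sets out from 18 and comes back at 28. Silylation of the non-chelated 4-hydroxyl (TBSCl 1 equiv, imidazole) gives 4-(TBS-oxy)-2-hydroxybenzaldehyde F3, and acylation of the remaining phenol (Boc2O, DMAP) gives the aryl tert-butyl carbonate F4. Neutral allylboration with 2-methylallylboronic acid pinacol ester, which avoids a metal alkoxide, gives the homoallylic alcohol F5. Under the conditions of step 15 this is converted into the oxaborinine F6, which is added to 17 under the conditions of step 16 to give the keto alcohol F7. Treatment with the magnesium amide BrMgN(iPr)2 (2.2 equiv, THF, −78 to 0 °C) forms the magnesium alkoxide and the magnesium enolate of the ketone; the alkoxide takes over the carbonate group from the neighbouring phenol oxygen, the phenoxide expels tert-butyl carbonate to give the ortho-quinone methide, and the magnesium enolate adds to it in a 6-exo Michael closure to give the cyclised ketone F8, in which the 2-hydroxyl of ring D is free. The conditions of step 18 convert F8 into 28.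

3. Step 12. Oxidative addition and insertion at the doubly ortho-substituted, electron-rich iodide may be slower than polymerisation of the vinyl ketone or hydrodeiodination. The fallback sets out from 11 and 14 and comes back at 17. Palladium-catalysed formylation (Pd(PPh3)4, CO, Bu3SnH, THF, 50 °C) gives the 8-formylflavone F9. Addition of the lithium enolate of 14 (LiN(SiMe3)2, THF, −78 °C) gives the aldol F10, and dehydration (MsCl, Et3N, CH2Cl2, 0 °C to rt) gives the E-enone 17.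

**Further compounds**

F1 | step 16 | 7-hydroxy analogue of enone 17 | CC(C)=CCOc1ccc(-c2oc3c(/C=C/C(=O)c4ccc(O[Si](C)(C)C(C)(C)C)c(CC=C(C)C)c4O[Si](C)(C)C(C)(C)C)c(O)cc(O[Si](C)(C)C(C)(C)C)c3c(=O)c2CC=C(C)C)c(O[Si](C)(C)C(C)(C)C)c1
F2 | step 16 | 7-hydroxy analogue of keto alcohol 24, (3R,4Z), C7 epimers | CC(C)=CCOc1ccc(-c2oc3c([C@H](CC(=O)c4ccc(O[Si](C)(C)C(C)(C)C)c(CC=C(C)C)c4O[Si](C)(C)C(C)(C)C)/C=C(C)\CC(O)c4ccc(O[Si](C)(C)C(C)(C)C)cc4O[Si](C)(C)C(C)(C)C)c(O)cc(O[Si](C)(C)C(C)(C)C)c3c(=O)c2CC=C(C)C)c(O[Si](C)(C)C(C)(C)C)c1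
F3 | step 17 | 4-(TBS-oxy)-2-hydroxybenzaldehyde | O=Cc1ccc(O[Si](C)(C)C(C)(C)C)cc1O
F4 | step 17 | tert-butyl 2-formyl-5-(TBS-oxy)phenyl carbonate | CC(C)(C)OC(=O)Oc1cc(O[Si](C)(C)C(C)(C)C)ccc1C=O
F5 | step 17 | rac-tert-butyl 2-(1-hydroxy-3-methylbut-3-en-1-yl)-5-(TBS-oxy)phenyl carbonate | CC(=C)CC(O)c1ccc(O[Si](C)(C)C(C)(C)C)cc1OC(=O)OC(C)(C)C
F6 | step 17 | rac-tert-butyl 2-(2-hydroxy-4-methyl-5,6-dihydro-2H-1,2-oxaborinin-6-yl)-5-(TBS-oxy)phenyl carbonate | OB1C=C(C)CC(c2ccc(O[Si](C)(C)C(C)(C)C)cc2OC(=O)OC(C)(C)C)O1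
F7 | step 17 | analogue of 24 with a tert-butyl carbonate at the 2-oxygen of ring D, (3R,4Z), C7 epimers | CC(C)=CCOc1ccc(-c2oc3c([C@H](CC(=O)c4ccc(O[Si](C)(C)C(C)(C)C)c(CC=C(C)C)c4O[Si](C)(C)C(C)(C)C)/C=C(C)\CC(O)c4ccc(O[Si](C)(C)C(C)(C)C)cc4OC(=O)OC(C)(C)C)c(O[Si](C)(C)C(C)(C)C)cc(O[Si](C)(C)C(C)(C)C)c3c(=O)c2CC=C(C)C)c(O[Si](C)(C)C(C)(C)C)c1
F8 | step 17 | analogue of 27 with a free 2-hydroxyl on ring D, (1S,5R,6S) | CC(C)=CCOc1ccc(-c2oc3c([C@H]4C=C(C)C[C@@H](c5ccc(O[Si](C)(C)C(C)(C)C)cc5O)[C@@H]4C(=O)c4ccc(O[Si](C)(C)C(C)(C)C)c(CC=C(C)C)c4O[Si](C)(C)C(C)(C)C)c(O[Si](C)(C)C(C)(C)C)cc(O[Si](C)(C)C(C)(C)C)c3c(=O)c2CC=C(C)C)c(O[Si](C)(C)C(C)(C)C)c1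
F9 | step 12 | 4-oxo-3-prenyl-2-[4-(prenyloxy)-2-(TBS-oxy)phenyl]-5,7-bis(TBS-oxy)-4H-chromene-8-carbaldehyde | CC(C)=CCOc1ccc(-c2oc3c(C=O)c(O[Si](C)(C)C(C)(C)C)cc(O[Si](C)(C)C(C)(C)C)c3c(=O)c2CC=C(C)C)c(O[Si](C)(C)C(C)(C)C)c1
F10 | step 12 | 3-Fl-3-hydroxy-1-[3-prenyl-2,4-bis(TBS-oxy)phenyl]propan-1-one (racemic carbinol) | CC(C)=CCOc1ccc(-c2oc3c(C(O)CC(=O)c4ccc(O[Si](C)(C)C(C)(C)C)c(CC=C(C)C)c4O[Si](C)(C)C(C)(C)C)c(O[Si](C)(C)C(C)(C)C)cc(O[Si](C)(C)C(C)(C)C)c3c(=O)c2CC=C(C)C)c(O[Si](C)(C)C(C)(C)C)c1
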